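**Retrosynthetic overview**

- The target is a bicyclo[3.2.1]oct-2-en-8-one with bridgeheads C1 (allyl) and C5 (OMe), a C2=C3(OMe)–C4H(OH) bridge, a C6(aryl)–C7(methyl) bridge and the C8 ketone bridge. The strategy rests on C5: a fully substituted, oxygen-bearing carbon bonded at once to oxygenated C4, the C8 carbonyl and benzylic C6, which is the pattern left when C6 shifts from C4 to C5 in an acyloin rearrangement.
- End game, read backwards: aryl acetate off; C4 carbinol from the C4 enone by hydride from the C8 face; C5–OMe from C5–OH.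
- Key disconnection C5–C6: the 5-hydroxy-4,8-dione comes from a bicyclo[2.2.2]octenedione (same atom labels, C4 a methoxylated bridgehead, C5 and C8 the 1,2-dione) by ether cleavage and 1,2-shift of C6 from C4 to C5.
- The bicyclo[2.2.2]octenedione comes from an endo Diels–Alder reaction (bonds C1–C7 and C4–C6) of 6-allyl-3,4-dimethoxy-o-benzoquinone with (E)-isoeugenyl acetate, followed by resolution. The quinone comes from 2,3,4-trimethoxyphenol by O-allylation, Claisen rearrangement and IBX oxidation.
- Ring order: arene, then o-quinone, then bicyclo[2.2.2]octene (both new six-membered rings in one step), then bicyclo[3.2.1]octene (five-membered ring C1–C7–C6–C5–C8 closed by the shift).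

Key step: step 6

Remark: the atom labels C1–C8 of the target are kept for every bicyclic compound. The phenol is carried as its acetate because a para-acyloxyaryl group does not support benzylic ionisation under the Lewis acid of the key step. 2,3,4-Trimethoxyphenol and (E)-isoeugenyl acetate are taken as commercial. In step 4 the dienophile is used in about twofold excess and the surplus is recovered unchanged.

**Route**

Step 1
Reactants: 1 2,3,4-trimethoxyphenol; 2 allyl bromide
Product: 3 1,2,3-trimethoxy-4-(prop-2-en-1-yloxy)benzene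
Conditions: K2CO3, acetone, reflux
Reagents that add atoms: none
Why: Williamson ether synthesis: the phenoxide formed with K2CO3 displaces bromide from the allylic halide (SN2), and O-alkylation should dominate in acetone.

Step 2
Reactants: 3 1,2,3-trimethoxy-4-(prop-2-en-1-yloxy)benzene
Product: 4 2,3,4-trimethoxy-6-(prop-2-en-1-yl)phenol
Conditions: N,N-diethylaniline, 200 °C, sealed tube, argon
Reagents that add atoms: none
Why: Aromatic Claisen rearrangement: the [3,3]-shift can end productively only at the one ortho carbon that carries hydrogen, after which tautomerisation restores the phenol.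

Step 3
Reactants: 4 2,3,4-trimethoxy-6-(prop-2-en-1-yl)phenol
Product: 5 o-quinone 3,4-dimethoxy-6-(prop-2-en-1-yl)cyclohexa-3,5-diene-1,2-dione (used at once in solution)
Conditions: IBX (1.2 equiv), DMF, 0 °C → rt, dark; Et2O/aq. NaHCO3 work-up
Reagents that add atoms: 2-iodoxybenzoic acid (IBX), O=C1OI(=O)(O)c2ccccc12
Why: IBX ortho-oxygenation of a phenol: the iodine-bound oxygen is delivered to the methoxy-bearing ortho carbon and the resulting mixed ketal collapses with loss of methanol to the o-quinone (oxidative demethylation of a guaiacol-type phenol), the two remaining ring methoxy groups stabilising the quinone as vinylogous esters.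

Step 4
Reactants: 5 o-quinone 3,4-dimethoxy-6-(prop-2-en-1-yl)cyclohexa-3,5-diene-1,2-dione; 6 (E)-isoeugenyl acetate
Product: 7 racemic (1R*,4R*,7R*,8S*)-8-(4-acetoxy-3-methoxyphenyl)-4,5-dimethoxy-7-methyl-1-(prop-2-en-1-yl)bicyclo[2.2.2]oct-5-ene-2,3-dione
Conditions: Sc(OTf)3 (20 mol %), CH2Cl2–MeCN 9:1, 4 Å MS, −40 → 0 °C, dark; dienophile in twofold excess
Reagents that add atoms: none
Why: Lewis acid-catalysed inverse-electron-demand Diels–Alder reaction of an o-quinone carbodiene with a styrene-type alkene, a pure addition in which every atom of both partners ends in the adduct: Sc(OTf)3 chelated by the two carbonyl oxygens lowers the diene LUMO and occupies the oxygens, the propenyl β-carbon (C7) should bond to the allyl-bearing terminus C1 (the 1,6-acceptor position that carries no methoxy group) and benzylic C6 to methoxylated C4, the endo transition state places the aryl group under the diene (syn to C2=C3 in the adduct) and suprafacial addition to the E-alkene sets aryl and methyl trans, with the methyl group syn to the dione bridge.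

Step 5
Reactants: 7 racemic Diels–Alder adduct
Product: 8 (1R,4R,7R,8S)-8-(4-acetoxy-3-methoxyphenyl)-4,5-dimethoxy-7-methyl-1-(prop-2-en-1-yl)bicyclo[2.2.2]oct-5-ene-2,3-dione
Conditions: preparative SFC, amylose tris(3,5-dimethylphenylcarbamate) phase, CO2/2-propanol, amber glassware
Reagents that add atoms: none
Why: Resolution of enantiomers by chromatography on a chiral stationary phase; no bond is made or broken, and the enantiomer to be carried on is identified by anomalous-dispersion X-ray analysis or chiroptical comparison.

Step 6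
Reactants: 8 (1R,4R,7R,8S)-bicyclo[2.2.2]oct-5-ene-2,3-dione adduct
Product: 11 4-[(1R,5S,6S,7R)-5-hydroxy-3-methoxy-7-methyl-4,8-dioxo-1-(prop-2-en-1-yl)bicyclo[3.2.1]oct-2-en-6-yl]-2-methoxyphenyl acetate, via dichloroboryl ketolate 9 (not isolated), via rearranged dichloroboryl alkoxide 10 (not isolated)
Conditions: BCl3 (1.5 equiv), CH2Cl2, −78 → 0 °C, dark; then pH 7 buffer
Reagents that add atoms: none
Why: BCl3 binds the methoxy oxygen on bridgehead C4 and the neighbouring C5 carbonyl, chloride removes the methyl group (Lewis-acid ether cleavage next to a carbonyl), and in boron ketolate 9 the C4–C6 bond, held by the cage about 30° from the C5 π* axis, shifts suprafacially from C4 to C5 while C4–O becomes the C4 carbonyl, giving alkoxide 10 and, after hydrolysis, 11; a shift that ran ahead of methyl loss through the O-methyl oxocarbenium ion would end at the same compound. The closest known reaction type is the α-ketol (acyloin) rearrangement that turns bicyclo[2.2.2]octane ketols into bicyclo[3.2.1]octane ketols under Lewis acid or alkoxide promotion. The five-membered ring C1–C7–C6–C5–C8 is closed by the new C5–C6 bond in a 1,2-migration (ring contraction of the six-membered ring C1–C7–C6–C4–C5–C8, with C4 passing into the three-carbon bridge), not by an external cyclisation. C5 is the one new stereocentre and can form only with the geometry the cage allows, the new bond arising on the face where C6 already sits; C6 migrates with retention, so the aryl group stays syn to the C2=C3 bridge, and C1 and C7 are untouched. The step needs migration to C5 and not to C8, which is secured because only C4 carries the oxygen that can become a carbonyl, and migration of benzylic C6 rather than vinylic C3, both bonds being equally aligned: only C6 migration gives the conjugated 3-methoxy-2-en-4-one and relieves the eclipsed 1,2-dione, and since ketol shifts are reversible at the boron ketolate stage this isomer should collect. The aryl acetate withholds the stabilisation that would let the C4–C6 bond ionise at C6 instead of migrating.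

Step 7
Reactants: 11 5-hydroxy-bicyclo[3.2.1]oct-2-ene-4,8-dione
Product: 12 4-[(1R,5S,6S,7R)-3,5-dimethoxy-7-methyl-4,8-dioxo-1-(prop-2-en-1-yl)bicyclo[3.2.1]oct-2-en-6-yl]-2-methoxyphenyl acetate
Conditions: MeOTf (5 equiv), 2,6-di-tert-butyl-4-methylpyridine (6 equiv), CH2Cl2, rt → 40 °C
Reagents that add atoms: methyl trifluoromethanesulfonate, COS(=O)(=O)C(F)(F)F
Why: O-Alkylation of a tertiary alcohol with methyl triflate under non-basic conditions (Williamson-type methylation with a hindered pyridine as acid scavenger): no alkoxide is formed, so the ketol cannot shift again and the non-enolisable 1,3-diketone is not opened by retro-Claisen cleavage.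

Step 8
Reactants: 12 3,5-dimethoxy-bicyclo[3.2.1]oct-2-ene-4,8-dione
Product: 13 4-[(1R,4S,5R,6S,7R)-4-hydroxy-3,5-dimethoxy-7-methyl-8-oxo-1-(prop-2-en-1-yl)bicyclo[3.2.1]oct-2-en-6-yl]-2-methoxyphenyl acetate
Conditions: NaBH4 (1.0 equiv), CeCl3·7H2O (1.2 equiv), MeOH–CH2Cl2, −78 °C; acetone, then aq. NH4Cl
Reagents that add atoms: none
Why: Luche reduction: the cerium-modified methoxyborohydride should add 1,2 to the conjugated C4 ketone in preference to the C8 ketone flanked by two fully substituted carbons, and hydride should come from the C8 face because the other face of C4 is covered by the endo aryl group on C6, which sets C4 as S with the hydroxyl syn to the C6–C7 bridge.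

Step 9
Reactants: 13 O-acetyl allylic alcohol
Product: 14 (1R,4S,5R,6S,7R)-4-hydroxy-6-(4-hydroxy-3-methoxyphenyl)-3,5-dimethoxy-7-methyl-1-(prop-2-en-1-yl)bicyclo[3.2.1]oct-2-en-8-one (CNP0330966.1)
Conditions: NH4OAc (10 equiv), MeOH–H2O 4:1, rt
Reagents that add atoms: none
Why: Mild, near-neutral methanolysis of an aryl acetate (acyl transfer to the solvent mediated by NH4OAc); the absence of strong base should spare the β-hydroxy ketone (retro-aldol) and the para-hydroxybenzyl ketone (quinone methide extrusion).

**Compound list**

1 | 2,3,4-trimethoxyphenol | COc1ccc(O)c(OC)c1OC | starting material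
2 | allyl bromide (3-bromoprop-1-ene) | C=CCBr | starting material
3 | 1,2,3-trimethoxy-4-(prop-2-en-1-yloxy)benzene | C=CCOc1ccc(OC)c(OC)c1OC | intermediate
4 | 2,3,4-trimethoxy-6-(prop-2-en-1-yl)phenol | C=CCc1cc(OC)c(OC)c(OC)c1O | intermediate
5 | 3,4-dimethoxy-6-(prop-2-en-1-yl)cyclohexa-3,5-diene-1,2-dione (o-quinone) | C=CCC1=CC(OC)=C(OC)C(=O)C1=O | intermediate
6 | (E)-isoeugenyl acetate, 2-methoxy-4-[(1E)-prop-1-en-1-yl]phenyl acetate | C/C=C/c1ccc(OC(C)=O)c(OC)c1 | starting material
7 | racemic (1R*,4R*,7R*,8S*)-8-(4-acetoxy-3-methoxyphenyl)-4,5-dimethoxy-7-methyl-1-(prop-2-en-1-yl)bicyclo[2.2.2]oct-5-ene-2,3-dione (aryl syn to the C5=C6 etheno bridge; methyl syn to the dione bridge; racemate, one enantiomer drawn) | C=CC[C@@]12C=C(OC)[C@@](OC)(C(=O)C1=O)[C@H](c1ccc(OC(C)=O)c(OC)c1)[C@H]2C | intermediate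
8 | (1R,4R,7R,8S)-8-(4-acetoxy-3-methoxyphenyl)-4,5-dimethoxy-7-methyl-1-(prop-2-en-1-yl)bicyclo[2.2.2]oct-5-ene-2,3-dione (single enantiomer) | C=CC[C@@]12C=C(OC)[C@@](OC)(C(=O)C1=O)[C@H](c1ccc(OC(C)=O)c(OC)c1)[C@H]2C | intermediate
9 | dichloroboryl ether of the C4 bridgehead alkoxide of O-demethylated 8 (configuration as in 8) | C=CC[C@@]12C=C(OC)[C@@](OB(Cl)Cl)(C(=O)C1=O)[C@H](c1ccc(OC(C)=O)c(OC)c1)[C@H]2C | intermediate (not isolated)
10 | dichloroboryl ether of the C5 alkoxide of 11 (configuration as in 11) | C=CC[C@@]12C=C(OC)C(=O)[C@@](OB(Cl)Cl)(C1=O)[C@H](c1ccc(OC(C)=O)c(OC)c1)[C@H]2C | intermediate (not isolated)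
11 | 4-[(1R,5S,6S,7R)-5-hydroxy-3-methoxy-7-methyl-4,8-dioxo-1-(prop-2-en-1-yl)bicyclo[3.2.1]oct-2-en-6-yl]-2-methoxyphenyl acetate | C=CC[C@@]12C=C(OC)C(=O)[C@@](O)(C1=O)[C@H](c1ccc(OC(C)=O)c(OC)c1)[C@H]2C | intermediate
12 | 4-[(1R,5S,6S,7R)-3,5-dimethoxy-7-methyl-4,8-dioxo-1-(prop-2-en-1-yl)bicyclo[3.2.1]oct-2-en-6-yl]-2-methoxyphenyl acetate | C=CC[C@@]12C=C(OC)C(=O)[C@@](OC)(C1=O)[C@H](c1ccc(OC(C)=O)c(OC)c1)[C@H]2C | intermediate
13 | 4-[(1R,4S,5R,6S,7R)-4-hydroxy-3,5-dimethoxy-7-methyl-8-oxo-1-(prop-2-en-1-yl)bicyclo[3.2.1]oct-2-en-6-yl]-2-methoxyphenyl acetate | C=CC[C@@]12C=C(OC)[C@H](O)[C@@](OC)(C1=O)[C@H](c1ccc(OC(C)=O)c(OC)c1)[C@H]2C | intermediate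
14 | (1R,4S,5R,6S,7R)-4-hydroxy-6-(4-hydroxy-3-methoxyphenyl)-3,5-dimethoxy-7-methyl-1-(prop-2-en-1-yl)bicyclo[3.2.1]oct-2-en-8-one | C=CC[C@@]12C=C(OC)[C@H](O)[C@@](OC)(C1=O)[C@H](c1ccc(O)c(OC)c1)[C@H]2C | target

**Step count**

Total step count: 9. Longest linear sequence: 9 steps (1 to 14).

**Steps most likely to fail**

Step 6 (acyloin shift). The bridgehead ether may be cleaved without migration at temperatures the rest of the molecule tolerates. Vinylic C3 may migrate instead of C6, the product may undergo a further ketol shift, or the enol-ether methyl group may be lost. The fallback separates the two events and drives the shift with an alkoxide instead of a Lewis acid. Starting from 8, BCl3 at −78 °C with a cold methanol quench should give the free bridgehead ketol (1R,4R,7R,8S)-8-(4-acetoxy-3-methoxyphenyl)-4-hydroxy-5-methoxy-7-methyl-1-(prop-2-en-1-yl)bicyclo[2.2.2]oct-5-ene-2,3-dione F1. Its potassium alkoxide (KN(SiMe3)2, THF, −78 → −40 °C, then AcOH) should undergo the classical base-induced α-ketol rearrangement, in which the alkoxide pushes C6 onto C5. The route is rejoined at 11.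

Step 4 (Diels–Alder reaction). Cycloaddition to the acetate-deactivated propenylarene may be slow enough that the quinone dimerises or tautomerises to a quinone methide. A polar intermediate may also close through oxygen, or the reverse orientation may compete. The fallback uses a far more nucleophilic dienophile and exchanges the phenol protecting group afterwards. Commercial (E)-isoeugenol with TBSCl and imidazole in DMF should give tert-butyl{2-methoxy-4-[(1E)-prop-1-en-1-yl]phenoxy}dimethylsilane F2. F2 and 5 under Sc(OTf)3 at −78 °C should give the racemic silyl ether adduct, 8-[4-(tert-butyldimethylsilyloxy)-3-methoxyphenyl]-4,5-dimethoxy-7-methyl-1-(prop-2-en-1-yl)bicyclo[2.2.2]oct-5-ene-2,3-dione F3. Bu4NF buffered with AcOH should free the phenol, 8-(4-hydroxy-3-methoxyphenyl)-4,5-dimethoxy-7-methyl-1-(prop-2-en-1-yl)bicyclo[2.2.2]oct-5-ene-2,3-dione F4, which is acetylated at once (Ac2O, pyridine). The route is rejoined at 7.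

Step 8 (Luche reduction). Hydride may add to the strained C8 ketone in competition with C4, or attack C4 from the aryl face. The fallback replaces substrate control by catalyst control. From 12, an oxazaborolidine-catalysed (Corey–Bakshi–Shibata) reduction with (R)-1-methyl-3,3-diphenyltetrahydro-1H,3H-pyrrolo[1,2-c][1,3,2]oxazaborole and catecholborane in toluene at −78 °C is used; catecholborane leaves the allyl group alone. The oxazaborolidine needs a carbonyl with one accessible lone pair, which C8 between two quaternary carbons lacks. With quaternary C5 as the large substituent, the (R)-catalyst should deliver hydride to the C8 face of C4; should the alkenyl carbon C3 act as the large group, the (S)-catalyst is used instead. The route is rejoined at 13.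

**Further compounds**

F1 | step 6 | (1R,4R,7R,8S)-8-(4-acetoxy-3-methoxyphenyl)-4-hydroxy-5-methoxy-7-methyl-1-(prop-2-en-1-yl)bicyclo[2.2.2]oct-5-ene-2,3-dione | C=CC[C@@]12C=C(OC)[C@@](O)(C(=O)C1=O)[C@H](c1ccc(OC(C)=O)c(OC)c1)[C@H]2C
F2 | step 4 | tert-butyl{2-methoxy-4-[(1E)-prop-1-en-1-yl]phenoxy}dimethylsilane | C/C=C/c1ccc(O[Si](C)(C)C(C)(C)C)c(OC)c1
F3 | step 4 | racemic 8-[4-(tert-butyldimethylsilyloxy)-3-methoxyphenyl]-4,5-dimethoxy-7-methyl-1-(prop-2-en-1-yl)bicyclo[2.2.2]oct-5-ene-2,3-dione (one enantiomer drawn) | C=CC[C@@]12C=C(OC)[C@@](OC)(C(=O)C1=O)[C@H](c1ccc(O[Si](C)(C)C(C)(C)C)c(OC)c1)[C@H]2C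
F4 | step 4 | racemic 8-(4-hydroxy-3-methoxyphenyl)-4,5-dimethoxy-7-methyl-1-(prop-2-en-1-yl)bicyclo[2.2.2]oct-5-ene-2,3-dione (one enantiomer drawn) | C=CC[C@@]12C=C(OC)[C@@](OC)(C(=O)C1=O)[C@H](c1ccc(O)c(OC)c1)[C@H]2C
F0 | step 8 | none | none
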